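**Strategy.** Ring A (C1–C5, C10) with its C1=C10 alkene is read as a Diels–Alder adduct of the ring B diene C2=C1–C10=C5 and a methacrylate C3=C4. Because the free C13–OH and the C4 ester are formally a lactone plus methanol, the methacrylate is hung on O13. A type 2 intramolecular Diels–Alder reaction of this triene then forms C2–C3 and C4–C5 in one operation, leaves C1=C10 as the bridgehead alkene of a temporary nine-membered lactone, and lets the tether anchored through C11 on C9 fix the face at C5 and the ester-endo geometry at C4. Methanolysis and acetylation finish the target.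

Key step: step 9

Remark on the chemistry: halimane-type numbering is used (ring A C1–C5/C10, ring B C5–C10, side chain C11–C15, C16 the methyl on C13). The target is taken as (4S,5R,8R,9S,13R,14S), which places H5, the C4, C8 and C9 methyls on one face and C11 and the C4 ester on the other. In step 1 the ligand antipode that gives the 3R product is used.

**Step 1**
Reactants: 1 2-methylcyclohex-2-en-1-one
Product: 3 trimethyl{[(3R)-2,3-dimethylcyclohex-1-en-1-yl]oxy}silane, via aluminium enolate 2 (not isolated)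
Conditions: Me3Al, Cu(O2CC4H3S) (copper thiophene-2-carboxylate, cat.), BINOL/bis(1-phenylethyl)amine phosphoramidite ligand (cat.), Et2O, −30 °C; then Me3SiOTf, THF, −30 → 0 °C
Reagents that add atoms: trimethylaluminium C[Al](C)C; trimethylsilyl triflate C[Si](C)(C)OS(=O)(=O)C(F)(F)F
Why: copper-catalysed asymmetric conjugate addition of a methyl group sets C8 (3R) under ligand control, and O-silylation of the aluminium enolate fixes the tetrasubstituted enol ether needed for the next step.

**Step 2**
Reactants: 3 trimethyl{[(3R)-2,3-dimethylcyclohex-1-en-1-yl]oxy}silane; 4 but-3-en-2-one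
Product: 5 (2S,3R)-2,3-dimethyl-2-(3-oxobutyl)cyclohexan-1-one
Conditions: BF3·OEt2, i-PrOH, CH2Cl2/MeNO2, −78 °C
Reagents that add atoms: none
Why: Mukaiyama–Michael addition in which the enone approaches the enol ether anti to the pseudoaxial C8 methyl, so the new quaternary C9 (2S) carries its methyl cis to the C8 methyl and the C11 chain trans to it.

**Step 3**
Reactants: 5 (2S,3R)-2,3-dimethyl-2-(3-oxobutyl)cyclohexan-1-one; 6 triethyl phosphonoacetate
Product: 7 ethyl (E)-5-[(1S,2R)-1,2-dimethyl-6-oxocyclohexyl]-3-methylpent-2-enoate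
Conditions: NaH, THF, 0 → 40 °C
Reagents that add atoms: none
Why: Horner–Wadsworth–Emmons olefination that should react only at the unhindered methyl ketone (the ring ketone is flanked by the quaternary C9) and favour the E-enoate, the minor Z isomer being removed by chromatography.

**Step 4**
Reactants: 7 ethyl (E)-5-[(1S,2R)-1,2-dimethyl-6-oxocyclohexyl]-3-methylpent-2-enoate
Product: 8 ethyl (E)-5-[(1S,6R)-1,6-dimethyl-2-{[(trifluoromethyl)sulfonyl]oxy}cyclohex-2-en-1-yl]-3-methylpent-2-enoate
Conditions: KN(SiMe3)2, THF, −78 °C; then PhNTf2, −78 → 0 °C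
Reagents that add atoms: N-phenylbis(trifluoromethanesulfonimide) O=S(=O)(N(c1ccccc1)S(=O)(=O)C(F)(F)F)C(F)(F)F
Why: kinetic enolate triflation in which the ketone can enolise only towards C5 (C9 is quaternary) and is deprotonated faster than the less acidic γ-positions of the enoate, giving the C10=C5 enol triflate.

**Step 5**
Reactants: 8 ethyl (E)-5-[(1S,6R)-1,6-dimethyl-2-{[(trifluoromethyl)sulfonyl]oxy}cyclohex-2-en-1-yl]-3-methylpent-2-enoate; 9 tributyl(vinyl)stannane
Product: 10 ethyl (E)-5-[(1S,6R)-2-ethenyl-1,6-dimethylcyclohex-2-en-1-yl]-3-methylpent-2-enoate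
Conditions: Pd(PPh3)4 (cat.), LiCl, THF, 65 °C
Reagents that add atoms: none
Why: Stille coupling of an enol triflate with a vinylstannane installs C1=C2 and completes the diene C2=C1–C10=C5 without touching the stereocentres.

**Step 6**
Reactants: 10 ethyl (E)-5-[(1S,6R)-2-ethenyl-1,6-dimethylcyclohex-2-en-1-yl]-3-methylpent-2-enoate
Product: 11 (E)-5-[(1S,6R)-2-ethenyl-1,6-dimethylcyclohex-2-en-1-yl]-3-methylpent-2-en-1-ol
Conditions: i-Bu2AlH, CH2Cl2, −78 °C; aqueous potassium sodium tartrate
Reagents that add atoms: none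
Why: 1,2-reduction of the α,β-unsaturated ester gives the E-allylic alcohol, and the unactivated diene is inert to the hydride.

**Step 7**
Reactants: 11 (E)-5-[(1S,6R)-2-ethenyl-1,6-dimethylcyclohex-2-en-1-yl]-3-methylpent-2-en-1-ol
Product: 12 {(2S,3S)-3-[2-((1S,6R)-2-ethenyl-1,6-dimethylcyclohex-2-en-1-yl)ethyl]-3-methyloxiran-2-yl}methanol
Conditions: t-BuOOH, Ti(OiPr)4 (cat.), L-(+)-diisopropyl tartrate (cat.), 4 Å molecular sieves, CH2Cl2, −20 °C
Reagents that add atoms: tert-butyl hydroperoxide CC(C)(C)OO
Why: Sharpless asymmetric epoxidation, which is directed by the allylic hydroxyl and leaves the diene alone, sets C13 and C14 as (13S,14S) under reagent control, as for other E-3,3-disubstituted allylic alcohols with the L-tartrate.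

**Step 8**
Reactants: 12 {(2S,3S)-3-[2-((1S,6R)-2-ethenyl-1,6-dimethylcyclohex-2-en-1-yl)ethyl]-3-methyloxiran-2-yl}methanol; 13 methacrylic acid
Product: 15 (2S,3R)-5-[(1S,6R)-2-ethenyl-1,6-dimethylcyclohex-2-en-1-yl]-3-methyl-3-(methacryloyloxy)pentane-1,2-diyl diacetate, via diol ester 14 (not isolated)
Conditions: Ti(OiPr)4, CH2Cl2, 0 °C; cold aqueous tartaric acid wash; crude directly: Ac2O, pyridine, DMAP (cat.), CH2Cl2, 0 °C
Reagents that add atoms: acetic anhydride CC(=O)OC(C)=O
Why: Ti(OiPr)4-mediated opening of a 2,3-epoxy alcohol by a carboxylic acid occurs at the tertiary C13 with inversion, giving the 13R ester beside the 14S,15-diol, and immediate acetylation of the primary and secondary hydroxyls should forestall migration of the methacryloyl group.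

**Step 9**
Reactants: 15 (2S,3R)-5-[(1S,6R)-2-ethenyl-1,6-dimethylcyclohex-2-en-1-yl]-3-methyl-3-(methacryloyloxy)pentane-1,2-diyl diacetate
Product: 16 (4S,5R,8R,9S,13R,14S)-14,15-diacetoxyhalim-1(10)-ene-4-carboxylic acid O13-lactone (ring A closed; C4–CO–O–C13 nine-membered lactone bridge)
Conditions: 1,2-dichlorobenzene (0.005 M), BHT (cat.), 170 °C, sealed tube
Reagents that add atoms: none
Why: Thermal concerted suprafacial [4+2] cycloaddition in which the diene C2=C1–C10=C5 carries the dienophile C3=C4 on a tether from its internal carbon C10 (through C9, C11, C12, C13, O and the ester carbonyl), the closest known reaction type being the type 2 intramolecular Diels–Alder reaction of ester-tethered acrylates on 2-substituted dienes that gives bridgehead-alkene lactones. Ring A closes by the [4+2] mode (bonds C2–C3 and C4–C5), and the temporary nine-membered lactone ring (C4, C=O, O, C13, C12, C11, C9, C10, C5) closes with it as the long bridge of a bicyclo[6.3.1] system whose C1=C10 alkene is an allowed bridgehead alkene. C5 is set by the tether, which starts at C11 on one face of ring B and cannot reach the other face without a strained trans-like bridge around C9–C10, so C4 should bond to C5 syn to C11 and anti to the pseudoaxial C9 methyl. C4 is set by the same tether, which can be closed only when the ester carbonyl lies endo over C10, placing the carboxyl trans to H5 and the C4 methyl exo. The step needs the 1,3-bridged orientation (C4 to C5) and not the 1,4-bridged one (C4 to C2), which the shorter bridge and the polarity of the diene should secure, since the unhindered terminus C2 is the one that bonds to the acrylate β-carbon C3. High dilution and a radical inhibitor are used to suppress intermolecular cycloaddition and polymerisation.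

**Step 10**
Reactants: 16 (4S,5R,8R,9S,13R,14S)-14,15-diacetoxyhalim-1(10)-ene-4-carboxylic acid O13-lactone
Product: 18 methyl (4S,5R,8R,9S,13R,14S)-13,14,15-trihydroxyhalim-1(10)-ene-4-carboxylate, via diol lactone 17 (not isolated)
Conditions: NaOMe, MeOH, 65 °C
Reagents that add atoms: methanol CO
Why: base-mediated transesterification removes both acetates, after which the strained tertiary lactone should be relayed by the neighbouring C14 and C15 alkoxides (1,2-acyl shifts) and released by methoxide as the methyl ester, with no epimerisable centre involved.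

**Step 11**
Reactants: 18 methyl (4S,5R,8R,9S,13R,14S)-13,14,15-trihydroxyhalim-1(10)-ene-4-carboxylate
Product: 19 methyl (4S,5R,8R,9S,13R,14S)-14,15-diacetoxy-13-hydroxyhalim-1(10)-ene-4-carboxylate (target CNP0238486.2)
Conditions: Ac2O, pyridine, CH2Cl2, 0 °C → rt
Reagents that add atoms: acetic anhydride CC(=O)OC(C)=O
Why: standard acetylation esterifies the primary C15 and secondary C14 hydroxyls, while the tertiary C13 hydroxyl should remain free in the absence of an acyl-transfer catalyst.

**Compound list**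
1 | 2-methylcyclohex-2-en-1-one | CC1=CCCCC1=O | starting material
2 | dimethylaluminium (3R)-2,3-dimethylcyclohex-1-en-1-olate | C[Al](C)OC1=C(C)[C@H](C)CCC1 | intermediate
3 | trimethyl{[(3R)-2,3-dimethylcyclohex-1-en-1-yl]oxy}silane | C[Si](C)(C)OC1=C(C)[C@H](C)CCC1 | intermediate
4 | but-3-en-2-one (methyl vinyl ketone) | CC(=O)C=C | starting material
5 | (2S,3R)-2,3-dimethyl-2-(3-oxobutyl)cyclohexan-1-one | O=C1CCC[C@@H](C)[C@]1(C)CCC(C)=O | intermediate
6 | triethyl phosphonoacetate | CCOC(=O)CP(=O)(OCC)OCC | starting material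
7 | ethyl (E)-5-[(1S,2R)-1,2-dimethyl-6-oxocyclohexyl]-3-methylpent-2-enoate | O=C1CCC[C@@H](C)[C@]1(C)CC/C(C)=C/C(=O)OCC | intermediate
8 | ethyl (E)-5-[(1S,6R)-1,6-dimethyl-2-{[(trifluoromethyl)sulfonyl]oxy}cyclohex-2-en-1-yl]-3-methylpent-2-enoate | O=S(=O)(OC1=CCC[C@@H](C)[C@]1(C)CC/C(C)=C/C(=O)OCC)C(F)(F)F | intermediate
9 | tributyl(vinyl)stannane | C=C[Sn](CCCC)(CCCC)CCCC | starting material
10 | ethyl (E)-5-[(1S,6R)-2-ethenyl-1,6-dimethylcyclohex-2-en-1-yl]-3-methylpent-2-enoate | C=CC1=CCC[C@@H](C)[C@]1(C)CC/C(C)=C/C(=O)OCC | intermediate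
11 | (E)-5-[(1S,6R)-2-ethenyl-1,6-dimethylcyclohex-2-en-1-yl]-3-methylpent-2-en-1-ol | C=CC1=CCC[C@@H](C)[C@]1(C)CC/C(C)=C/CO | intermediate
12 | {(2S,3S)-3-[2-((1S,6R)-2-ethenyl-1,6-dimethylcyclohex-2-en-1-yl)ethyl]-3-methyloxiran-2-yl}methanol | C=CC1=CCC[C@@H](C)[C@]1(C)CC[C@]2(C)O[C@H]2CO | intermediate
13 | methacrylic acid (2-methylprop-2-enoic acid) | CC(=C)C(=O)O | starting material
14 | (2S,3R)-5-[(1S,6R)-2-ethenyl-1,6-dimethylcyclohex-2-en-1-yl]-1,2-dihydroxy-3-methylpentan-3-yl 2-methylprop-2-enoate | C=CC1=CCC[C@@H](C)[C@]1(C)CC[C@@](C)(OC(=O)C(C)=C)[C@H](CO)O | intermediate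
15 | (2S,3R)-5-[(1S,6R)-2-ethenyl-1,6-dimethylcyclohex-2-en-1-yl]-3-methyl-3-(methacryloyloxy)pentane-1,2-diyl diacetate | C=CC1=CCC[C@@H](C)[C@]1(C)CC[C@@](C)(OC(=O)C(C)=C)[C@H](COC(C)=O)OC(C)=O | intermediate
16 | (4S,5R,8R,9S,13R,14S)-14,15-diacetoxyhalim-1(10)-ene-4-carboxylic acid O13-lactone | O=C3[C@@]1(C)CCC=C2[C@H]1CC[C@@H](C)[C@]2(C)CC[C@@](C)(O3)[C@H](COC(C)=O)OC(C)=O | intermediate
17 | (4S,5R,8R,9S,13R,14S)-14,15-dihydroxyhalim-1(10)-ene-4-carboxylic acid O13-lactone | O=C3[C@@]1(C)CCC=C2[C@H]1CC[C@@H](C)[C@]2(C)CC[C@@](C)(O3)[C@H](CO)O | intermediate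
18 | methyl (4S,5R,8R,9S,13R,14S)-13,14,15-trihydroxyhalim-1(10)-ene-4-carboxylate | COC(=O)[C@@]1(C)CCC=C2[C@H]1CC[C@@H](C)[C@]2(C)CC[C@@](C)(O)[C@H](CO)O | intermediate
19 | methyl (4S,5R,8R,9S,13R,14S)-14,15-diacetoxy-13-hydroxyhalim-1(10)-ene-4-carboxylate | COC(=O)[C@@]1(C)CCC=C2[C@H]1CC[C@@H](C)[C@]2(C)CC[C@@](C)(O)[C@H](COC(C)=O)OC(C)=O | target

**Total step count:** 11. **Longest linear sequence:** 11 steps (1 → 19).

**Steps most likely to fail**

Step 9 (key cycloaddition). The nine-membered bridge may close too slowly, so that oligomerisation, the 1,4-bridged orientation or thermal elimination of the tertiary ester takes over. Fallback without a tether: diene ester 10 is heated with methyl methacrylate (BHT, sealed tube) to give the intermolecular Diels–Alder adduct F1, the isomer with C4 bonded to C5 on the C11 face and the ester endo being separated from its isomers. Selective i-Bu2AlH reduction of the conjugated ethyl ester (the C4 ester is neopentylic) gives allylic alcohol F2. Sharpless epoxidation with L-(+)-diisopropyl tartrate gives epoxy alcohol F3. Dilute HClO4 in aqueous THF then opens the epoxide at the tertiary C13 with inversion and returns to the route at triol ester 18.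

Step 10 (lactone methanolysis). Acyl substitution at the carbonyl on the quaternary C4 may stall after the acetates are lost, leaving the lactone or a ring-expanded lactone. Fallback by reduction and re-oxidation: lactone 16 is reduced with LiAlH4 (THF, 0 °C) to tetraol F4. The 14,15-diol is protected with 2,2-dimethoxypropane and pyridinium tosylate as acetonide F5. The C4 hydroxymethyl group is oxidised with DMP (the triacetoxy-benziodoxolone periodinane) to aldehyde F6 and with NaClO2/NaH2PO4/2-methylbut-2-ene to acid F7. Me3SiCHN2 gives methyl ester F8, and aqueous acetic acid removes the acetonide to rejoin the route at 18.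

Step 8 (epoxide opening by methacrylic acid). The methacryloyl group may migrate from the tertiary oxygen to the neighbouring hydroxyls before acetylation, or C13 may ionise with loss of configuration or elimination. Fallback that installs the ester last: epoxy alcohol 12 is hydrolysed with catalytic HClO4 in aqueous THF at 0 °C (water attacks C13 with inversion) to triol F9. Ac2O and pyridine give the 14,15-diacetate with free tertiary hydroxyl F10. Methacrylic anhydride with catalytic Sc(OTf)3 in MeCN at −20 °C then acylates the tertiary alcohol and returns to the route at 15.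

**Further compounds**
F1 | step 9 | methyl (4S,5R,8R,9S)-9-[(E)-5-ethoxy-3-methyl-5-oxopent-3-enyl] analogue of 18 (ring A closed, side chain ethyl E-enoate) | COC(=O)[C@@]1(C)CCC=C2[C@H]1CC[C@@H](C)[C@]2(C)CC/C(C)=C/C(=O)OCC
F2 | step 9 | methyl (4S,5R,8R,9S,13E)-15-hydroxyhalima-1(10),13-diene-4-carboxylate | COC(=O)[C@@]1(C)CCC=C2[C@H]1CC[C@@H](C)[C@]2(C)CC/C(C)=C/CO
F3 | step 9 | methyl (4S,5R,8R,9S,13S,14S)-13,14-epoxy-15-hydroxyhalim-1(10)-ene-4-carboxylate | COC(=O)[C@@]1(C)CCC=C2[C@H]1CC[C@@H](C)[C@]2(C)CC[C@]3(C)O[C@H]3CO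
F4 | step 10 | tetraol: C4 hydroxymethyl analogue of 18 (C4–CH2OH, 13,14,15-triol) | OC[C@@]1(C)CCC=C2[C@H]1CC[C@@H](C)[C@]2(C)CC[C@@](C)(O)[C@H](CO)O
F5 | step 10 | 14,15-O-isopropylidene derivative of the tetraol | OC[C@@]1(C)CCC=C2[C@H]1CC[C@@H](C)[C@]2(C)CC[C@@](C)(O)[C@@H]3COC(C)(C)O3
F6 | step 10 | C4 aldehyde of the 14,15-acetonide | O=C[C@@]1(C)CCC=C2[C@H]1CC[C@@H](C)[C@]2(C)CC[C@@](C)(O)[C@@H]3COC(C)(C)O3
F7 | step 10 | C4 carboxylic acid of the 14,15-acetonide | OC(=O)[C@@]1(C)CCC=C2[C@H]1CC[C@@H](C)[C@]2(C)CC[C@@](C)(O)[C@@H]3COC(C)(C)O3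
F8 | step 10 | methyl ester of the 14,15-acetonide (acetonide of 18) | COC(=O)[C@@]1(C)CCC=C2[C@H]1CC[C@@H](C)[C@]2(C)CC[C@@](C)(O)[C@@H]3COC(C)(C)O3
F9 | step 8 | (2S,3R)-5-[(1S,6R)-2-ethenyl-1,6-dimethylcyclohex-2-en-1-yl]-3-methylpentane-1,2,3-triol | C=CC1=CCC[C@@H](C)[C@]1(C)CC[C@@](C)(O)[C@H](CO)O
F10 | step 8 | (2S,3R)-5-[(1S,6R)-2-ethenyl-1,6-dimethylcyclohex-2-en-1-yl]-3-hydroxy-3-methylpentane-1,2-diyl diacetate | C=CC1=CCC[C@@H](C)[C@]1(C)CC[C@@](C)(O)[C@H](COC(C)=O)OC(C)=O
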